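Numbering: ring C1 (bears the isopropylidene) round to C6 (CH with the acid chain), C4 is CHMe, C5 quaternary; C11 and C12 are the methyls on C4 and C5, C13 the indolyl CH2. C11 and C13, cis on neighbouring ring atoms, are drawn into one γ-lactone (C11 acetal carbon, C13 carbonyl carbon) whose C4=C5 alkene is the 2π partner. One Diels–Alder addition of butadiene to this (5R)-menthyloxy-3-methylbutenolide forges C3–C4 and C5–C6, closes the carbocycle and fixes C4 and quaternary C5 opposite the menthyloxy group. The lactone is then taken apart: C11 becomes methyl, the C13 acid places oxygen on C1; C6 allylation, isopropylidenation and indole attachment follow.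

Key step: step 3

Convention: the target numbering above is used for every intermediate; β is the ring face that carries C11 and C13, α the face that carries C12.
Assumption: the (5R) acetal epimer 6 is taken to be the crystalline one, as in closely related 5-menthyloxybutenolides; if it is not, the epimers would be separated by chromatography and 5 re-equilibrated with acid.

## Route

Step 1
Reactants: 1 3-methylfuran-2-carboxylic acid
Product: 3 5-hydroxy-3-methylfuran-2(5H)-one (racemic), via furan endoperoxide 2 (not isolated)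
Conditions: O2, rose bengal (cat.), hν (visible), MeOH, 0 °C
Reagents that add atoms: oxygen, O=O
Why: Sensitised singlet-oxygen [4+2] photooxygenation of the furan, followed by decarboxylative fragmentation of the endoperoxide, should turn the carboxyl-bearing carbon into the lactone carbonyl next to the methyl group and C5 into the hemiacetal; the new centre is racemic and is fixed in step 2.

Step 2
Reactants: 3 5-hydroxy-3-methylfuran-2(5H)-one; 4 (−)-menthol
Product: 6 (5R)-3-methyl-5-[(1R,2S,5R)-menthyloxy]furan-2(5H)-one, via (5S)-menthyloxy epimer 5 (not isolated)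
Conditions: CSA (cat.), toluene, reflux, Dean–Stark; crystallisation from hexane, liquor re-equilibrated (CSA) and recrystallised
Reagents that add atoms: none
Why: Acid-catalysed acetalisation (pseudo-ester formation) should give both acetal epimers, which interconvert through the oxocarbenium ion, so the (5R) centre is selected by crystallisation with recycling of the (5S) epimer.

Step 3
Reactants: 6 (5R)-3-methyl-5-[(1R,2S,5R)-menthyloxy]furan-2(5H)-one; 7 buta-1,3-diene
Product: 8 (3R,3aR,7aS)-7a-methyl-3-[(1R,2S,5R)-menthyloxy]-3a,4,7,7a-tetrahydro-2-benzofuran-1(3H)-one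
Conditions: buta-1,3-diene (excess), hydroquinone (cat.), toluene, sealed autoclave, 150 °C
Reagents that add atoms: none
Why: The step is a thermal, concerted, suprafacial [4π+2π] Diels–Alder cycloaddition, the closest known type being additions of simple 1,3-dienes to 5-alkoxyfuran-2(5H)-ones. The cyclohexene ring closes by cycloaddition, with C3–C4 and C5–C6 formed together across the butenolide C4=C5 bond, which enforces the cis fusion to the lactone. C4 is set by approach of the diene to the face anti to the menthyloxy group on the neighbouring acetal carbon C11, and the quaternary C5 follows from suprafacial addition, so C11 and C13 end up cis and C12 trans to them. Only π-facial selectivity is required, because the symmetric diene leaves no regiochemical or endo/exo question, and it is secured by the bulky menthyloxy substituent on the rigid five-membered ring. The α-methyl group lowers the dienophile reactivity, hence the high temperature, the excess of diene and the radical inhibitor.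

Step 4
Reactants: 8 Diels–Alder adduct
Product: 11 (3aR,7aS)-7a-methyl-3a,4,7,7a-tetrahydro-2-benzofuran-1(3H)-one, via formyl carboxylate 9 (not isolated), via hydroxy carboxylate 10 (not isolated)
Conditions: KOH, NaBH4, EtOH/H2O, 0 → 40 °C; then 2 M HCl
Reagents that add atoms: none
Why: Saponification of the pseudo-ester should release menthol and unmask the C11 aldehyde as its carboxylate, borohydride reduces it at once before C4 can epimerise, and acidification closes the hydroxy acid to the γ-lactone (carbonyl reduction then lactonisation), C4 and C5 being untouched.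

Step 5
Reactants: 11 cis-fused γ-lactone
Product: 12 (1S,6R)-1-methyl-6-[(phenylselanyl)methyl]cyclohex-3-ene-1-carboxylic acid
Conditions: (PhSe)2, NaBH4, DMF, 120 °C; then 1 M HCl
Reagents that add atoms: diphenyl diselenide, c1ccc(cc1)[Se][Se]c1ccccc1 (acting as sodium benzeneselenolate, [Na+].[Se-]c1ccccc1)
Why: SN2 alkyl–oxygen cleavage of the γ-lactone by the soft selenolate at the primary carbon C11 (lactone opening by benzeneselenolate) should free the C13 carboxylic acid without touching a stereocentre.

Step 6
Reactants: 12 seleno acid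
Product: 13 (1S,6R)-1,6-dimethylcyclohex-3-ene-1-carboxylic acid
Conditions: Bu3SnH, AIBN (cat.), toluene, 100 °C
Reagents that add atoms: none
Why: Radical chain reduction of the C–Se bond by tin hydride (reductive deselenation) should turn C11 into the C4 methyl group, hydrogen transfer to the primary radical being faster than its strained cyclisation onto the ring alkene.

Step 7
Reactants: 13 dimethylcyclohexene acid
Product: 14 (1S,2R,4R,5R)-4-iodo-1,2-dimethyl-6-oxabicyclo[3.2.1]octan-7-one
Conditions: I2, KI, NaHCO3, THF/H2O, 0 °C → rt, dark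
Reagents that add atoms: iodine, II
Why: In this iodolactonisation the C13 carboxylate should open the iodonium ion at C1 in a 5-exo, trans-diaxial manner, so oxygen is delivered to C1 on the β-face and iodine to C2 on the α-face, which tells the two alkene carbons apart.

Step 8
Reactants: 14 iodolactone
Product: 15 (1S,2R,5R)-1,2-dimethyl-6-oxabicyclo[3.2.1]oct-3-en-7-one
Conditions: DBU, toluene, 100 °C
Reagents that add atoms: none
Why: E2 dehydroiodination through the C3 hydrogen anti-periplanar to the axial iodide should give the C2=C3 alkene and leave the C1–O bond allylic; no stereocentre is affected.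

Step 9
Reactants: 15 allylic lactone
Product: 16 (1R,4R,5S)-5-(hydroxymethyl)-4,5-dimethylcyclohex-2-en-1-ol
Conditions: LiAlH4, THF, 0 °C → rt; H2O/NaOH work-up
Reagents that add atoms: none
Why: Hydride reduction of the lactone should give the C13 primary alcohol and the C1 allylic alcohol without touching the isolated ring alkene; the C1 carbinol centre is retained and removed in step 10.

Step 10
Reactants: 16 diol
Product: 17 (4R,5S)-5-(hydroxymethyl)-4,5-dimethylcyclohex-2-en-1-one
Conditions: MnO2 (activated, excess), CH2Cl2, rt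
Reagents that add atoms: none
Why: Chemoselective MnO2 oxidation of the allylic alcohol should give the C1 enone while the saturated neopentyl alcohol at C13 is left alone.

Step 11
Reactants: 17 hydroxy enone
Product: 18 (4R,5S)-5-({[tert-butyl(dimethyl)silyl]oxy}methyl)-4,5-dimethylcyclohex-2-en-1-one
Conditions: TBSCl, imidazole, DMF, rt
Reagents that add atoms: tert-butyldimethylsilyl chloride, CC(C)(C)[Si](C)(C)Cl
Why: Silylation of the primary alcohol (silyl ether protection) masks C13–OH for the enolate step and enlarges the β-face substituent on C5.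

Step 12
Reactants: 18 silyloxy enone
Product: 20 (4R,5R,6S)-5-({[tert-butyl(dimethyl)silyl]oxy}methyl)-4,5-dimethyl-6-(prop-2-en-1-yl)cyclohex-2-en-1-one, via lithium dienolate 19 (not isolated)
Conditions: LDA, THF, −78 °C; allyl bromide, −78 → −30 °C
Reagents that add atoms: allyl bromide, C=CCBr
Why: Kinetic α′-deprotonation gives the cross-conjugated dienolate, and its SN2 allylation (enolate alkylation) should take place at C6 on the α-face, anti to the pseudo-axial CH2OTBS group on C5 and away from the β-methyl C11, so the allyl group ends up trans to C13 and cis to C12 under kinetic control.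

Step 13
Reactants: 20 allyl enone
Product: 21 (2S,3R,4R)-3-({[tert-butyl(dimethyl)silyl]oxy}methyl)-3,4-dimethyl-2-(prop-2-en-1-yl)cyclohexan-1-one
Conditions: [(Ph3P)CuH]6, H2O, benzene, rt
Reagents that add atoms: none
Why: Copper hydride conjugate (1,4) reduction of the enone, with protonation of the copper enolate by water, should saturate C2=C3 without touching the terminal alkene, the silyl ether or the epimerisable C6 centre, since the enolate lies on the C2 side.

Step 14
Reactants: 21 allyl ketone
Product: 23 tert-butyl{[(1R,2R,6R)-1,6-dimethyl-3-(propan-2-ylidene)-2-(prop-2-en-1-yl)cyclohexyl]methoxy}dimethylsilane, via titanium pinacolate 22 (not isolated)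
Conditions: TiCl3, Zn–Cu, DME, reflux; then 21 and acetone (excess), slow addition, reflux
Reagents that add atoms: acetone, CC(C)=O
Why: McMurry mixed reductive carbonyl coupling with excess acetone on low-valent titanium should convert C1=O into the tetrasubstituted C1=C(CH3)2 alkene by deoxygenation of the mixed pinacolate; no stereocentre is formed and the non-basic medium is chosen to spare C6.

Step 15
Reactants: 23 isopropylidene silyl ether
Product: 24 [(1R,2R,6R)-1,6-dimethyl-3-(propan-2-ylidene)-2-(prop-2-en-1-yl)cyclohexyl]methanol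
Conditions: TBAF, THF, rt → 40 °C
Reagents that add atoms: none
Why: Fluoride-induced desilylation should free the C13 alcohol, nothing else in the molecule being sensitive to fluoride.

Step 16
Reactants: 24 neopentyl alcohol
Product: 25 (1R,2R,6R)-1,6-dimethyl-3-(propan-2-ylidene)-2-(prop-2-en-1-yl)cyclohexane-1-carbaldehyde
Conditions: Dess–Martin periodinane, CH2Cl2, rt
Reagents that add atoms: none
Why: Dess–Martin oxidation should give the C13 aldehyde, which has no α-hydrogen and so cannot enolise or epimerise, while both alkenes are inert.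

Step 17
Reactants: 25 C13 aldehyde; 26 indole
Product: 28 [(1R,2R,6R)-1,6-dimethyl-3-(propan-2-ylidene)-2-(prop-2-en-1-yl)cyclohexyl](1H-indol-3-yl)methanol (both carbinol epimers), via indol-1-ylmagnesium bromide 27 (not isolated)
Conditions: indole, EtMgBr, THF, rt; then 25, 0 °C → rt; H2O
Reagents that add atoms: none
Why: Addition of the ambident indolyl Grignard reagent through C3 to the aldehyde should form the C13–indole bond under non-acidic conditions; the new carbinol centre arises as a mixture that is erased in step 18.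

Step 18
Reactants: 28 indolyl carbinol
Product: 30 3-{[(1R,2S,6R)-1,6-dimethyl-3-(propan-2-ylidene)-2-(prop-2-en-1-yl)cyclohexyl]methyl}-1H-indole, via 3-alkylidene-3H-indole 29 (not isolated)
Conditions: LiAlH4, THF, reflux; H2O work-up
Reagents that add atoms: none
Why: In this LiAlH4 hydrogenolysis of a 3-indolylcarbinol, N-deprotonation and loss of the aluminium-bound oxygen should give a 3-alkylidene-3H-indole that takes up hydride at C13, a basic process that leaves both alkenes untouched.

Step 19
Reactants: 30 allyl indole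
Product: 32 3-[(1S,2R,3R)-2-(1H-indol-3-ylmethyl)-2,3-dimethyl-6-(propan-2-ylidene)cyclohexyl]propan-1-ol, via B-alkyl-9-BBN 31 (not isolated)
Conditions: 9-BBN, THF, 0 °C → rt; then NaOH, H2O2, 0 °C
Reagents that add atoms: hydrogen peroxide, OO
Why: Anti-Markovnikov hydroboration with 9-BBN should be selective for the monosubstituted alkene over the tetrasubstituted isopropylidene group, and alkaline peroxide oxidation of the borane gives the primary alcohol at C10.

Step 20
Reactants: 32 primary alcohol
Product: 33 3-[(1S,2R,3R)-2-(1H-indol-3-ylmethyl)-2,3-dimethyl-6-(propan-2-ylidene)cyclohexyl]propanal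
Conditions: SO3·pyridine, DMSO, Et3N, CH2Cl2, 0 °C
Reagents that add atoms: none
Why: Parikh–Doering oxidation (activated DMSO) should give the aldehyde under mild basic conditions that the free indole and the tetrasubstituted alkene tolerate.

Step 21
Reactants: 33 aldehyde
Product: 34 suaveolindole
Conditions: NaClO2, NaH2PO4, 2-methyl-2-butene (excess), t-BuOH/H2O, 0 °C → rt
Reagents that add atoms: sodium chlorite, [Na+].[O-]Cl=O
Why: Pinnick oxidation (chlorous acid) should convert the aldehyde into the carboxylic acid, the excess 2-methyl-2-butene trapping the hypochlorous acid by-product before it can attack the indole or the isopropylidene group.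

## Compound list

1 | 3-methylfuran-2-carboxylic acid | Cc1ccoc1C(=O)O | starting material
2 | 6-methyl-2,3,7-trioxabicyclo[2.2.1]hept-5-ene-1-carboxylic acid (furan endoperoxide, racemic) | CC1=CC2OOC1(C(=O)O)O2 | intermediate
3 | 5-hydroxy-3-methylfuran-2(5H)-one (racemic) | CC1=CC(O)OC1=O | intermediate
4 | (−)-menthol, (1R,2S,5R)-5-methyl-2-(propan-2-yl)cyclohexan-1-ol | C[C@@H]1CC[C@H]([C@@H](C1)O)C(C)C | starting material
5 | (5S)-3-methyl-5-[(1R,2S,5R)-menthyloxy]furan-2(5H)-one | CC1=C[C@@H](O[C@@H]2C[C@H](C)CC[C@H]2C(C)C)OC1=O | intermediate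
6 | (5R)-3-methyl-5-[(1R,2S,5R)-menthyloxy]furan-2(5H)-one | CC1=C[C@H](O[C@@H]2C[C@H](C)CC[C@H]2C(C)C)OC1=O | intermediate
7 | buta-1,3-diene | C=CC=C | starting material
8 | (3R,3aR,7aS)-7a-methyl-3-[(1R,2S,5R)-menthyloxy]-3a,4,7,7a-tetrahydro-2-benzofuran-1(3H)-one (cis-fused, menthyloxy anti to the cyclohexene) | C[C@]12CC=CC[C@H]1[C@H](O[C@@H]3C[C@H](C)CC[C@H]3C(C)C)OC2=O | intermediate
9 | potassium (1S,6R)-6-formyl-1-methylcyclohex-3-ene-1-carboxylate | [K+].C[C@]1(C([O-])=O)CC=CC[C@H]1C=O | intermediate
10 | potassium (1S,6R)-6-(hydroxymethyl)-1-methylcyclohex-3-ene-1-carboxylate | [K+].C[C@]1(C([O-])=O)CC=CC[C@H]1CO | intermediate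
11 | (3aR,7aS)-7a-methyl-3a,4,7,7a-tetrahydro-2-benzofuran-1(3H)-one | C[C@]12CC=CC[C@H]1COC2=O | intermediate
12 | (1S,6R)-1-methyl-6-[(phenylselanyl)methyl]cyclohex-3-ene-1-carboxylic acid | C[C@]1(C(=O)O)CC=CC[C@H]1C[Se]c1ccccc1 | intermediate
13 | (1S,6R)-1,6-dimethylcyclohex-3-ene-1-carboxylic acid | C[C@]1(C(=O)O)CC=CC[C@H]1C | intermediate
14 | (1S,2R,4R,5R)-4-iodo-1,2-dimethyl-6-oxabicyclo[3.2.1]octan-7-one | C[C@@H]1C[C@@H](I)[C@H]2C[C@]1(C)C(=O)O2 | intermediate
15 | (1S,2R,5R)-1,2-dimethyl-6-oxabicyclo[3.2.1]oct-3-en-7-one | C[C@@H]1C=C[C@H]2C[C@]1(C)C(=O)O2 | intermediate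
16 | (1R,4R,5S)-5-(hydroxymethyl)-4,5-dimethylcyclohex-2-en-1-ol | C[C@@H]1C=C[C@H](O)C[C@]1(C)CO | intermediate
17 | (4R,5S)-5-(hydroxymethyl)-4,5-dimethylcyclohex-2-en-1-one | C[C@@H]1C=CC(=O)C[C@]1(C)CO | intermediate
18 | (4R,5S)-5-({[tert-butyl(dimethyl)silyl]oxy}methyl)-4,5-dimethylcyclohex-2-en-1-one | C[C@@H]1C=CC(=O)C[C@]1(C)CO[Si](C)(C)C(C)(C)C | intermediate
19 | lithium cross-conjugated dienolate of 18 (O–Li on C1, C1=C6 and C2=C3) | [Li+].C[C@@H]1C=CC([O-])=C[C@]1(C)CO[Si](C)(C)C(C)(C)C | intermediate
20 | (4R,5R,6S)-5-({[tert-butyl(dimethyl)silyl]oxy}methyl)-4,5-dimethyl-6-(prop-2-en-1-yl)cyclohex-2-en-1-one (allyl α, trans to CH2OTBS) | C[C@@H]1C=CC(=O)[C@@H](CC=C)[C@]1(C)CO[Si](C)(C)C(C)(C)C | intermediate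
21 | (2S,3R,4R)-3-({[tert-butyl(dimethyl)silyl]oxy}methyl)-3,4-dimethyl-2-(prop-2-en-1-yl)cyclohexan-1-one | C[C@@H]1CCC(=O)[C@@H](CC=C)[C@]1(C)CO[Si](C)(C)C(C)(C)C | intermediate
22 | titanium-bound mixed pinacolate of 21 and acetone (drawn as the free 1,2-diol, C1 epimers) | C[C@@H]1CCC(O)(C(C)(C)O)[C@@H](CC=C)[C@]1(C)CO[Si](C)(C)C(C)(C)C | intermediate
23 | tert-butyl{[(1R,2R,6R)-1,6-dimethyl-3-(propan-2-ylidene)-2-(prop-2-en-1-yl)cyclohexyl]methoxy}dimethylsilane | C[C@@H]1CCC(=C(C)C)[C@@H](CC=C)[C@]1(C)CO[Si](C)(C)C(C)(C)C | intermediate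
24 | [(1R,2R,6R)-1,6-dimethyl-3-(propan-2-ylidene)-2-(prop-2-en-1-yl)cyclohexyl]methanol | C[C@@H]1CCC(=C(C)C)[C@@H](CC=C)[C@]1(C)CO | intermediate
25 | (1R,2R,6R)-1,6-dimethyl-3-(propan-2-ylidene)-2-(prop-2-en-1-yl)cyclohexane-1-carbaldehyde | C[C@@H]1CCC(=C(C)C)[C@@H](CC=C)[C@]1(C)C=O | intermediate
26 | indole | c1ccc2[nH]ccc2c1 | starting material
27 | indol-1-ylmagnesium bromide | Br[Mg]n1ccc2ccccc12 | intermediate
28 | [(1R,2R,6R)-1,6-dimethyl-3-(propan-2-ylidene)-2-(prop-2-en-1-yl)cyclohexyl](1H-indol-3-yl)methanol (both carbinol epimers) | C[C@@H]1CCC(=C(C)C)[C@@H](CC=C)[C@]1(C)C(O)c1c[nH]c2ccccc12 | intermediate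
29 | 3-alkylidene-3H-indole from 28 (C13=C3 of the indolenine, ring stereocentres as in 28) | C[C@@H]1CCC(=C(C)C)[C@@H](CC=C)[C@]1(C)C=C1C=Nc2ccccc12 | intermediate
30 | 3-{[(1R,2S,6R)-1,6-dimethyl-3-(propan-2-ylidene)-2-(prop-2-en-1-yl)cyclohexyl]methyl}-1H-indole | C[C@@H]1CCC(=C(C)C)[C@@H](CC=C)[C@]1(C)Cc1c[nH]c2ccccc12 | intermediate
31 | B-alkyl-9-borabicyclo[3.3.1]nonane from 30 (boron on the terminal chain carbon C10) | C[C@@H]1CCC(=C(C)C)[C@@H](CCCB2C3CCCC2CCC3)[C@]1(C)Cc1c[nH]c2ccccc12 | intermediate
32 | 3-[(1S,2R,3R)-2-(1H-indol-3-ylmethyl)-2,3-dimethyl-6-(propan-2-ylidene)cyclohexyl]propan-1-ol | C[C@@H]1CCC(=C(C)C)[C@@H](CCCO)[C@]1(C)Cc1c[nH]c2ccccc12 | intermediate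
33 | 3-[(1S,2R,3R)-2-(1H-indol-3-ylmethyl)-2,3-dimethyl-6-(propan-2-ylidene)cyclohexyl]propanal | C[C@@H]1CCC(=C(C)C)[C@@H](CCC=O)[C@]1(C)Cc1c[nH]c2ccccc12 | intermediate
34 | suaveolindole, 3-[(1S,2R,3R)-2-(1H-indol-3-ylmethyl)-2,3-dimethyl-6-(propan-2-ylidene)cyclohexyl]propanoic acid | CC(C)=C1CC[C@@H](C)[C@@](C)(Cc2c[nH]c3ccccc23)[C@@H]1CCC(=O)O | target

## Step count and risks

Total step count: 21. Longest linear sequence: 21 steps, from 1 to 34; menthol, butadiene and indole enter as purchased compounds.

Steps most likely to fail: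

Step 14. The mixed reductive coupling may stall at the hindered ketone while acetone couples with itself, and titanium-mediated enolisation may scramble C6. The fallback sets out from 21 and returns at 23. Addition of dilithiated isobutyric acid (isobutyric acid, 2 LDA, THF, −78 → 0 °C) to the ketone would give the β-hydroxy acid F1. Benzenesulfonyl chloride in pyridine would close the spiro β-lactone F2. Heating at about 150 °C would expel CO2 by thermal [2+2] cycloreversion and deliver 23 (β-lactone route to tetrasubstituted alkenes).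

Step 12. Facial discrimination at C6 may be poor, or proton exchange between product and enolate may equilibrate C6 towards the β-allyl epimer, which is expected to be the more stable one. The fallback sets out from 18 and returns at 20. The dienolate 19 would be O-acylated with allyl chloroformate (TMEDA, THF, −78 °C) to the allyl dienyl carbonate F3. Pd2(dba)3 with a chiral phosphinooxazoline ligand (the enantiomer that reinforces α-face attack) in THF would then effect a decarboxylative allylic alkylation of the Tsuji type under neutral, catalyst-controlled conditions to give 20.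

Step 21. Electrophilic chlorine released during the chlorite oxidation may attack the unprotected indole or the tetrasubstituted alkene. The fallback sets out from 30 and returns at 34. Boc2O with DMAP in MeCN would give the N-Boc indole F4. 9-BBN would give the alkylborane F5, which NaBO3 would oxidise to the N-Boc primary alcohol F6. TEMPO with PhI(OAc)2 in MeCN/H2O would give the N-Boc acid F7, and K2CO3 in MeOH would remove the carbamate to give 34.

## Further compounds

F1 | step 14 | 2-[(2S,3R,4R)-3-({[tert-butyl(dimethyl)silyl]oxy}methyl)-1-hydroxy-3,4-dimethyl-2-(prop-2-en-1-yl)cyclohexyl]-2-methylpropanoic acid (C1 epimers) | C[C@@H]1CCC(O)(C(C)(C)C(=O)O)[C@@H](CC=C)[C@]1(C)CO[Si](C)(C)C(C)(C)C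
F2 | step 14 | (5S,6R,7R)-6-({[tert-butyl(dimethyl)silyl]oxy}methyl)-3,3,6,7-tetramethyl-5-(prop-2-en-1-yl)-1-oxaspiro[3.5]nonan-2-one (spiro epimers) | C[C@@H]1CCC2(OC(=O)C2(C)C)[C@@H](CC=C)[C@]1(C)CO[Si](C)(C)C(C)(C)C
F3 | step 12 | allyl (3R,4R)-3-({[tert-butyl(dimethyl)silyl]oxy}methyl)-3,4-dimethylcyclohexa-1,5-dien-1-yl carbonate | C[C@@H]1C=CC(OC(=O)OCC=C)=C[C@]1(C)CO[Si](C)(C)C(C)(C)C
F4 | step 21 | tert-butyl 3-{[(1R,2S,6R)-1,6-dimethyl-3-(propan-2-ylidene)-2-(prop-2-en-1-yl)cyclohexyl]methyl}-1H-indole-1-carboxylate | C[C@@H]1CCC(=C(C)C)[C@@H](CC=C)[C@]1(C)Cc1cn(C(=O)OC(C)(C)C)c2ccccc12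
F5 | step 21 | B-alkyl-9-borabicyclo[3.3.1]nonane from F4 (boron on C10) | C[C@@H]1CCC(=C(C)C)[C@@H](CCCB2C3CCCC2CCC3)[C@]1(C)Cc1cn(C(=O)OC(C)(C)C)c2ccccc12
F6 | step 21 | tert-butyl 3-{[(1R,2S,6R)-2-(3-hydroxypropyl)-1,6-dimethyl-3-(propan-2-ylidene)cyclohexyl]methyl}-1H-indole-1-carboxylate | C[C@@H]1CCC(=C(C)C)[C@@H](CCCO)[C@]1(C)Cc1cn(C(=O)OC(C)(C)C)c2ccccc12
F7 | step 21 | 3-[(1S,2R,3R)-2-{[1-(tert-butoxycarbonyl)-1H-indol-3-yl]methyl}-2,3-dimethyl-6-(propan-2-ylidene)cyclohexyl]propanoic acid | C[C@@H]1CCC(=C(C)C)[C@@H](CCC(=O)O)[C@]1(C)Cc1cn(C(=O)OC(C)(C)C)c2ccccc12
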